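The plan rests on reading the O1–C2 bond of the dihydrofuran ring, with C2 carrying a 2-propenyl branch next to the oxygenated C3, as the contracted form of the O1–CMe2–C3(OH) unit of a 2,2-dimethylchroman-3-ol. Activation of that C3 hydroxyl lets O1 migrate from the gem-dimethyl carbon to C3; in one operation this closes the five-membered ring, inverts the carbinol carbon to give the trans-2,3 pattern and releases the isopropenyl alkene that later becomes the acrolein. The precursor is the (3R,4S)-4-silyloxy-2,2-dimethylchroman-3-ol already carrying the complete C6 side-chain ester, reached by Jacobsen epoxidation of a chromene.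

Key step: step 7

Remark: chroman atoms are numbered O1, C2, C3, C4, C4a, C5–C8, C8a; dihydrobenzofuran atoms O1, C2, C3, C3a, C4–C7, C7a.
Remark: 3-methylbut-2-enal is used as its catalogue diethyl acetal 2, because the amine-catalysed chromenylation of a para-acyl phenol runs cleanly with the acetal.
Remark: the side chain is completed before the epoxidation, so that the esterification meets a single hydroxyl group.

Step 1
Reactants: 1 4-hydroxyacetophenone; 2 1,1-diethoxy-3-methylbut-2-ene
Product: 4 6-acetyl-2,2-dimethyl-2H-chromene, via ortho-quinone methide 3 (not isolated)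
Conditions: 3-picoline (0.25 equiv), p-xylene, reflux, EtOH distilled off
Reagents that add atoms: none
Why: Amine-catalysed phenol–enal acetal chromenylation, in which acetal exchange and ortho C-alkylation are followed by loss of ethanol to the ortho-quinone methide 3 and oxa-6π electrocyclisation; the acetal variant suits electron-poor phenols, and the para-acetyl group leaves only the two equivalent ortho positions.

Step 2
Reactants: 4 6-acetyl-2,2-dimethyl-2H-chromene
Product: 5 (R)-1-(2,2-dimethyl-2H-chromen-6-yl)ethanol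
Conditions: RuCl[(R,R)-TsDPEN](p-cymene) (1 mol %), HCO2H/Et3N (5:2), CH2Cl2, 30 °C
Reagents that add atoms: none
Why: Noyori asymmetric transfer hydrogenation of an aryl methyl ketone, in which the (R,R)-ligated ruthenium hydride should deliver hydride to the Si face and set the (R)-carbinol, while the unactivated chromene alkene is not reduced and formic acid makes the reduction irreversible.

Step 3
Reactants: 5 (R)-1-(2,2-dimethyl-2H-chromen-6-yl)ethanol; 6 (R)-2-methylbutanoic acid
Product: 7 (R)-1-(2,2-dimethyl-2H-chromen-6-yl)ethyl (R)-2-methylbutanoate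
Conditions: DCC, DMAP (cat.), CH2Cl2, 0 °C to rt
Reagents that add atoms: none
Why: Steglich esterification forms the acyl–oxygen bond only, so the carbinol centre is retained, and low temperature with catalytic DMAP should keep the α-centre of the acid from epimerising; 5 has no other hydroxyl group.

Step 4
Reactants: 7 (R)-1-(2,2-dimethyl-2H-chromen-6-yl)ethyl (R)-2-methylbutanoate
Product: 8 (R)-1-[(3R,4R)-3,4-epoxy-2,2-dimethylchroman-6-yl]ethyl (R)-2-methylbutanoate
Conditions: (R,R)-[N,N'-bis(3,5-di-tert-butylsalicylidene)cyclohexane-1,2-diaminato]MnCl (4 mol %), 4-phenylpyridine N-oxide (0.2 equiv), NaOCl (aq, pH 11.3, Na2HPO4), CH2Cl2, 0 °C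
Reagents that add atoms: NaOCl, [Na+].[O-]Cl
Why: Jacobsen epoxidation of a 6-substituted 2,2-dimethylchromene, a favoured substrate class, in which the (R,R)-catalyst should transfer oxygen to the face that gives the (3R,4R)-epoxide under catalyst control; any minor isomer would be a diastereomer of 8.

Step 5
Reactants: 8 (R)-1-[(3R,4R)-3,4-epoxy-2,2-dimethylchroman-6-yl]ethyl (R)-2-methylbutanoate
Product: 9 (R)-1-[(3R,4S)-3,4-dihydroxy-2,2-dimethylchroman-6-yl]ethyl (R)-2-methylbutanoate
Conditions: HClO4 (cat., 0.05 M aq), THF–H2O, 0 °C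
Reagents that add atoms: water, O
Why: Acid-catalysed epoxide hydrolysis, in which water attacks the benzylic C4 anti to the breaking C–O bond (inversion at C4, retention at C3) to give the trans-diol; the strained benzylic epoxide should react in dilute cold acid well before the side-chain ester ionises.

Step 6
Reactants: 9 (R)-1-[(3R,4S)-3,4-dihydroxy-2,2-dimethylchroman-6-yl]ethyl (R)-2-methylbutanoate
Product: 10 (R)-1-[(3R,4S)-4-(tert-butyldimethylsilyloxy)-3-hydroxy-2,2-dimethylchroman-6-yl]ethyl (R)-2-methylbutanoate
Conditions: TBSCl (1.1 equiv), imidazole, DMF, 0 °C to rt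
Reagents that add atoms: tert-butyldimethylsilyl chloride, CC(C)(C)[Si](C)(C)Cl
Why: Regioselective silylation with a bulky silyl chloride should take the more accessible benzylic C4 hydroxyl, because the C3 hydroxyl is neopentyl-like and flanked by both C2 methyl groups; no stereocentre is touched.

Step 7
Reactants: 10 (R)-1-[(3R,4S)-4-(tert-butyldimethylsilyloxy)-3-hydroxy-2,2-dimethylchroman-6-yl]ethyl (R)-2-methylbutanoate
Product: 13 (R)-1-[(2R,3S)-3-(tert-butyldimethylsilyloxy)-2-(prop-1-en-2-yl)-2,3-dihydrobenzofuran-5-yl]ethyl (R)-2-methylbutanoate, via chroman C3 triflate 11 (not isolated), via bridged aryloxonium triflate 12 (not isolated)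
Conditions: Tf2O (1.2 equiv), 2,6-di-tert-butyl-4-methylpyridine (3 equiv), CH2Cl2, −78 °C to 0 °C
Reagents that add atoms: none
Why: Tf2O turns the C3 hydroxyl into triflate 11, which is equatorial in the trans-diequatorial half-chair, so the O1–CMe2 bond lies antiperiplanar to the C3–OTf bond. A lone pair of O1 displaces triflate from the rear of C3, closing the dihydrofuran ring in a 5-exo-tet sense (3-exo-tet for the transient oxiranium ring of 12); 12 then opens at its tertiary carbon and the hindered pyridine removes a methyl proton to leave the 2-propenyl group. The closest known reaction type is the anchimerically assisted six-to-five ring contraction of 2,2-dimethylchroman-3-ols and flavan-3-ols on sulfonylation or deoxyfluorination, a Wagner–Meerwein-type 1,2-shift of the ring oxygen. The one new stereocentre, dihydrobenzofuran C2 (the former chroman C3), is set by the inversion of the backside displacement, while the silyloxy carbon is untouched, so the trans-3,4 pattern of 10 becomes the trans-2,3 pattern of 13 (2R,3S). The step needs O1 participation to outrun participation by the C4 oxygen, methyl shift or aryl shift, and needs proton loss from a methyl group and not from C2–H. The bulky, weakly donating silyl ether and the diequatorial conformer should secure the first; the non-nucleophilic base, the six available methyl hydrogens and the inductive deactivation of C2–H by O1 should secure the second.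

Step 8
Reactants: 13 (R)-1-[(2R,3S)-3-(tert-butyldimethylsilyloxy)-2-(prop-1-en-2-yl)-2,3-dihydrobenzofuran-5-yl]ethyl (R)-2-methylbutanoate
Product: 14 (R)-1-[(2R,3S)-3-hydroxy-2-(prop-1-en-2-yl)-2,3-dihydrobenzofuran-5-yl]ethyl (R)-2-methylbutanoate
Conditions: Bu4NF, AcOH (1:1), THF, 0 °C to rt
Reagents that add atoms: none
Why: Fluoride desilylation driven by the Si–F bond cleaves only the Si–O bond, and the acetic acid buffer should keep the 3-hydroxy-2,3-dihydrobenzofuran from dehydrating to the benzofuran and leave the ester intact.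

Step 9
Reactants: 14 (R)-1-[(2R,3S)-3-hydroxy-2-(prop-1-en-2-yl)-2,3-dihydrobenzofuran-5-yl]ethyl (R)-2-methylbutanoate; 15 isovaleryl chloride
Product: 16 (2R,3S)-5-{(R)-1-[(R)-2-methylbutanoyloxy]ethyl}-2-(prop-1-en-2-yl)-2,3-dihydrobenzofuran-3-yl 3-methylbutanoate
Conditions: Et3N, DMAP (cat.), CH2Cl2, 0 °C
Reagents that add atoms: none
Why: DMAP-catalysed acylation of the only free hydroxyl with an acid chloride proceeds at oxygen with retention at C3, under basic conditions that avoid ionising either benzylic C–O bond.

Step 10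
Reactants: 16 (2R,3S)-5-{(R)-1-[(R)-2-methylbutanoyloxy]ethyl}-2-(prop-1-en-2-yl)-2,3-dihydrobenzofuran-3-yl 3-methylbutanoate
Product: 18 (2R,3S)-5-{(R)-1-[(R)-2-methylbutanoyloxy]ethyl}-2-(3-oxoprop-1-en-2-yl)-2,3-dihydrobenzofuran-3-yl 3-methylbutanoate, via allylic alcohol 17 (not isolated)
Conditions: SeO2 (0.5 equiv), t-BuOOH (3 equiv), CH2Cl2, rt; filter, concentrate; then MnO2, CH2Cl2, rt
Reagents that add atoms: SeO2, O=[Se]=O (transfers the oxygen atom); tert-butyl hydroperoxide, CC(C)(C)OO (reoxidant and net oxygen source)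
Why: Riley allylic oxidation by ene reaction of SeO2 at the terminal alkene carbon and [2,3]-sigmatropic shift should oxidise the methyl group rather than the oxygen-deactivated C2–H methine, giving alcohol 17 and some enal, and MnO2 then takes the crude allylic alcohol to the aldehyde; no stereocentre is involved.

Compound list
1 | 4-hydroxyacetophenone | CC(=O)c1ccc(O)cc1 | starting material
2 | 1,1-diethoxy-3-methylbut-2-ene (diethyl acetal of 3-methylbut-2-enal) | CCOC(OCC)C=C(C)C | starting material
3 | 4-acetyl-6-(3-methylbut-2-en-1-ylidene)cyclohexa-2,4-dien-1-one (ortho-quinone methide, not isolated) | CC(C)=CC=C1C=C(C(C)=O)C=CC1=O | intermediate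
4 | 6-acetyl-2,2-dimethyl-2H-chromene | CC1(C)Oc2ccc(C(C)=O)cc2C=C1 | intermediate
5 | (R)-1-(2,2-dimethyl-2H-chromen-6-yl)ethanol | CC1(C)Oc2ccc([C@@H](C)O)cc2C=C1 | intermediate
6 | (R)-2-methylbutanoic acid | CC[C@@H](C)C(=O)O | starting material
7 | (R)-1-(2,2-dimethyl-2H-chromen-6-yl)ethyl (R)-2-methylbutanoate | CC1(C)Oc2ccc([C@@H](C)OC(=O)[C@H](C)CC)cc2C=C1 | intermediate
8 | (R)-1-[(3R,4R)-3,4-epoxy-2,2-dimethylchroman-6-yl]ethyl (R)-2-methylbutanoate | CC1(C)Oc2ccc([C@@H](C)OC(=O)[C@H](C)CC)cc2[C@H]3O[C@@H]13 | intermediate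
9 | (R)-1-[(3R,4S)-3,4-dihydroxy-2,2-dimethylchroman-6-yl]ethyl (R)-2-methylbutanoate (trans-diol) | CC1(C)Oc2ccc([C@@H](C)OC(=O)[C@H](C)CC)cc2[C@H](O)[C@H]1O | intermediate
10 | (R)-1-[(3R,4S)-4-(tert-butyldimethylsilyloxy)-3-hydroxy-2,2-dimethylchroman-6-yl]ethyl (R)-2-methylbutanoate (key-step precursor) | CC1(C)Oc2ccc([C@@H](C)OC(=O)[C@H](C)CC)cc2[C@H](O[Si](C)(C)C(C)(C)C)[C@H]1O | intermediate
11 | C3 trifluoromethanesulfonate of 10, (3R,4S) (not isolated) | CC1(C)Oc2ccc([C@@H](C)OC(=O)[C@H](C)CC)cc2[C@H](O[Si](C)(C)C(C)(C)C)[C@H]1OS(=O)(=O)C(F)(F)F | intermediate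
12 | bridged aryloxonium triflate, O1 bonded to C8a, to the CMe2 carbon and to the former C3 (not isolated) | CC1(C)[C@@H]2[C@@H](O[Si](C)(C)C(C)(C)C)c3cc([C@@H](C)OC(=O)[C@H](C)CC)ccc3[O+]12.[O-]S(=O)(=O)C(F)(F)F | intermediate
13 | (R)-1-[(2R,3S)-3-(tert-butyldimethylsilyloxy)-2-(prop-1-en-2-yl)-2,3-dihydrobenzofuran-5-yl]ethyl (R)-2-methylbutanoate (key-step product, trans) | C=C(C)[C@H]1Oc2ccc([C@@H](C)OC(=O)[C@H](C)CC)cc2[C@@H]1O[Si](C)(C)C(C)(C)C | intermediate
14 | (R)-1-[(2R,3S)-3-hydroxy-2-(prop-1-en-2-yl)-2,3-dihydrobenzofuran-5-yl]ethyl (R)-2-methylbutanoate | C=C(C)[C@H]1Oc2ccc([C@@H](C)OC(=O)[C@H](C)CC)cc2[C@@H]1O | intermediate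
15 | isovaleryl chloride (3-methylbutanoyl chloride) | CC(C)CC(=O)Cl | starting material
16 | (2R,3S)-5-{(R)-1-[(R)-2-methylbutanoyloxy]ethyl}-2-(prop-1-en-2-yl)-2,3-dihydrobenzofuran-3-yl 3-methylbutanoate | C=C(C)[C@H]1Oc2ccc([C@@H](C)OC(=O)[C@H](C)CC)cc2[C@@H]1OC(=O)CC(C)C | intermediate
17 | (2R,3S)-2-(3-hydroxyprop-1-en-2-yl)-5-{(R)-1-[(R)-2-methylbutanoyloxy]ethyl}-2,3-dihydrobenzofuran-3-yl 3-methylbutanoate (not isolated) | C=C(CO)[C@H]1Oc2ccc([C@@H](C)OC(=O)[C@H](C)CC)cc2[C@@H]1OC(=O)CC(C)C | intermediate
18 | (2R,3S)-5-{(R)-1-[(R)-2-methylbutanoyloxy]ethyl}-2-(3-oxoprop-1-en-2-yl)-2,3-dihydrobenzofuran-3-yl 3-methylbutanoate (CNP0154159.1) | C=C(C=O)[C@H]1Oc2ccc([C@@H](C)OC(=O)[C@H](C)CC)cc2[C@@H]1OC(=O)CC(C)C | target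

Total step count: 10 steps.
Longest linear sequence: 10 steps, from 1 to 18; compounds 2, 6 and 15 are purchased and enter in steps 1, 3 and 9.

Steps most likely to fail

Step 7. The ionising triflate may leak into other channels: participation of the C4 oxygen from the diaxial conformer, a methyl or aryl shift, or proton loss from C2–H instead of a methyl group. The fallback separates the skeletal change from the alkene-forming event. It sets out from 10, which is mesylated (MsCl, Et3N, CH2Cl2, 0 °C) to the isolable C3 mesylate F1. Solvolysis of F1 in aqueous acetone buffered with CaCO3 at about 60 °C should trigger the same O1 shift, with water capturing the oxonium ion at its tertiary carbon to give the ring-contracted tertiary alcohol F2. Burgess dehydration of F2 in warm toluene, a syn elimination that draws on six methyl hydrogens, should then give the isopropenyl compound, and the fallback comes back to the route at 13.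

Step 10. The allylic oxidation may be accompanied by acid-promoted loss of isovaleric acid with aromatisation to the benzofuran, by attack at the C2–H methine, or by incomplete oxidation. The fallback sets out from 16 and replaces the selenium chemistry by halogenation and oxygen transfer. Ene-type allylic chlorination of the isopropenyl group with HOCl generated from Ca(OCl)2 and CO2 in CH2Cl2–H2O at 0 °C should give the 2-(chloromethyl)vinyl compound F3. Amine N-oxide oxidation of this allylic chloride (Me3NO, DMSO, rt, Ganem oxidation) should give the enal, and the fallback comes back to the route at 18.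

Step 5. Trans selectivity may erode because the benzylic cation at C4, stabilised by the ortho ring oxygen, can be captured from both faces; the para-alkoxybenzylic side-chain ester may also ionise in acid. The fallback postpones the side chain so that the para-acetyl group tempers O1 during the opening and no labile ester is present. It sets out from 4, which is epoxidised under the conditions of step 4 to the epoxy ketone F4. Cold dilute HClO4 should open F4 to the trans-diol ketone F5, and TBSCl with imidazole should give the C4 silyl ether F6. Transfer hydrogenation of F6 as in step 2 should give the (R)-carbinol F7. Steglich esterification of F7 with 6 (one equivalent, 0 °C) should occur at the unhindered side-chain hydroxyl and leave the neopentyl-like C3 hydroxyl free, and the fallback comes back to the route at 10.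

Further compounds
F1 | step 7 | (R)-1-[(3R,4S)-4-(tert-butyldimethylsilyloxy)-3-(methanesulfonyloxy)-2,2-dimethylchroman-6-yl]ethyl (R)-2-methylbutanoate | CC1(C)Oc2ccc([C@@H](C)OC(=O)[C@H](C)CC)cc2[C@H](O[Si](C)(C)C(C)(C)C)[C@H]1OS(C)(=O)=O
F2 | step 7 | (R)-1-[(2S,3S)-3-(tert-butyldimethylsilyloxy)-2-(2-hydroxypropan-2-yl)-2,3-dihydrobenzofuran-5-yl]ethyl (R)-2-methylbutanoate (same spatial arrangement as 13; the C2 descriptor changes by priority only) | CC(C)(O)[C@H]1Oc2ccc([C@@H](C)OC(=O)[C@H](C)CC)cc2[C@@H]1O[Si](C)(C)C(C)(C)C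
F3 | step 10 | (2R,3S)-2-(3-chloroprop-1-en-2-yl)-5-{(R)-1-[(R)-2-methylbutanoyloxy]ethyl}-2,3-dihydrobenzofuran-3-yl 3-methylbutanoate | C=C(CCl)[C@H]1Oc2ccc([C@@H](C)OC(=O)[C@H](C)CC)cc2[C@@H]1OC(=O)CC(C)C
F4 | step 5 | (3R,4R)-6-acetyl-3,4-epoxy-2,2-dimethylchroman | CC1(C)Oc2ccc(C(C)=O)cc2[C@H]3O[C@@H]13
F5 | step 5 | (3R,4S)-6-acetyl-2,2-dimethylchroman-3,4-diol | CC1(C)Oc2ccc(C(C)=O)cc2[C@H](O)[C@H]1O
F6 | step 5 | (3R,4S)-6-acetyl-4-(tert-butyldimethylsilyloxy)-2,2-dimethylchroman-3-ol | CC1(C)Oc2ccc(C(C)=O)cc2[C@H](O[Si](C)(C)C(C)(C)C)[C@H]1O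
F7 | step 5 | (3R,4S)-4-(tert-butyldimethylsilyloxy)-6-[(R)-1-hydroxyethyl]-2,2-dimethylchroman-3-ol | CC1(C)Oc2ccc([C@@H](C)O)cc2[C@H](O[Si](C)(C)C(C)(C)C)[C@H]1O
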